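**Retrosynthetic overview**
1. Target ⇒ its 6,8-dimethoxy lactone, by chelation-controlled cleavage of the 8-O-methyl ether (last step).
2. Side chain ⇒ cross-metathesis/hydrogenation of (S)-3-vinyl-6,8-dimethoxy-3,4-dihydroisocoumarin with undec-10-en-5-one (made from hex-5-enylmagnesium bromide and pentanoyl chloride).
3. Key disconnection, lactone C3–O bond ⇒ 2-(but-3-enyl)-4,6-dimethoxybenzoic acid: an enantioselective allylic C–H oxidative lactonisation makes this C–O bond, ring B and the only stereocenter in one step.
4. ArCH2–CH2 bond ⇒ lateral allylation of 2,4-dimethoxy-6-methylbenzoic acid with allyl bromide.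
5. Ring order: aromatic ring A is bought; lactone ring B is the only ring formed (step 2).

Assumption: C3 of the target is (R) as written in the SMILES, and 2,4-dimethoxy-6-methylbenzoic acid, allyl bromide, 6-bromohex-1-ene and pentanoyl chloride are bought.

**Step 1**
Reactants: 1 2,4-dimethoxy-6-methylbenzoic acid; 2 3-bromoprop-1-ene (allyl bromide)
Product: 5 2-(but-3-en-1-yl)-4,6-dimethoxybenzoic acid, via lateral dilithio dianion 3 (not isolated), via lithium carboxylate 4 (not isolated)
Conditions: LiN(iPr)2 (2.2 equiv), THF, −78 → 0 °C; 2 (1.1 equiv), −78 °C → rt; then 1 M HCl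
Reagents that add atoms: none
Why: Two equivalents of amide base give the carboxylate-stabilised benzylic (lateral) dianion, whose carbanion is far more nucleophilic than the carboxylate and is C-allylated by SN2 displacement (lateral lithiation–alkylation of an o-toluic acid dianion); no stereocenter is formed.

**Step 2**
Reactants: 5 2-(but-3-en-1-yl)-4,6-dimethoxybenzoic acid
Product: 6 (3S)-3-ethenyl-6,8-dimethoxy-3,4-dihydro-1H-isochromen-1-one
Conditions: Pd(OAc)2 (10 mol%), chiral aryl sulfoxide–oxazoline ligand (ArSOX type, 10 mol%, enantiomer chosen to give (S)-6), 2,6-dimethyl-1,4-benzoquinone (1.5 equiv), Ph2P(O)OH (10 mol%), toluene, 45 °C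
Reagents that add atoms: none
Why: Proposed new method: the sulfoxide-ligated divalent palladium carboxylate of 5 cleaves an allylic C–H bond at the homobenzylic CH2 to give a π-allylpalladium species that still carries the benzoate, the two π-allyl faces interconvert by π–σ–π isomerisation through the unsubstituted terminus, and quinone-induced C–O bond formation at the internal terminus (six-membered ring; the eight-membered alternative is disfavoured) takes place in the chiral pocket of the sulfoxide–oxazoline ligand, so this C–O bond-forming event closes ring B and sets C3 as (S); the closest known reaction types are the Pd(OAc)2/bis-sulfoxide allylic C–H macrolactonisation and the Pd(OAc)2/sulfoxide–oxazoline enantioselective allylic C–H oxidation of alkenols to chromans and isochromans, neither of which has been shown for benzoic acids closing a benzo-fused δ-lactone.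

**Step 3**
Reactants: 7 6-bromohex-1-ene; 8 pentanoyl chloride
Product: 10 undec-10-en-5-one, via Grignard reagent 9 (not isolated)
Conditions: Mg, THF, 0 °C → rt; then added to 8, Fe(acac)3 (3 mol%), THF, −78 °C
Reagents that add atoms: none
Why: Iron-catalysed acylation of a Grignard reagent with an acid chloride is faster than Grignard addition to the ketone formed, so the reaction stops at the ketone and the terminal alkene is untouched; no stereocenter.

**Step 4**
Reactants: 6 (3S)-3-ethenyl-6,8-dimethoxy-3,4-dihydro-1H-isochromen-1-one; 10 undec-10-en-5-one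
Product: 12 (3R)-6,8-dimethoxy-3-(7-oxoundecyl)-3,4-dihydro-1H-isochromen-1-one, via cross-metathesis alkene 11 (not isolated)
Conditions: 10 (3 equiv), second-generation Hoveyda–Grubbs catalyst RuCl2(H2IMes)(=CH-C6H4-2-OiPr) (5 mol%), CH2Cl2, 40 °C; then EtOAc, PtO2 (5 mol%), H2 (1 atm), rt, same flask
Reagents that add atoms: none
Why: Olefin cross-metathesis of the vinyl group of 6 with excess terminal alkene 10 gives the (E)-alkene 11 with loss of ethene, and mild Pt-catalysed hydrogenation then saturates only the C=C bond (ketone, lactone and arene survive), so C3 keeps its configuration and only its descriptor changes from S to R because the alkenyl substituent becomes an alkyl chain.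

**Step 5**
Reactants: 12 (3R)-6,8-dimethoxy-3-(7-oxoundecyl)-3,4-dihydro-1H-isochromen-1-one
Product: 14 (3R)-8-hydroxy-6-methoxy-3-(7-oxoundecyl)-3,4-dihydro-1H-isochromen-1-one, via dichloroboryl ether 13 (not isolated)
Conditions: BCl3 (2.5 equiv), CH2Cl2, −78 → 0 °C; then H2O
Reagents that add atoms: none
Why: BCl3 binds in a six-membered chelate between the lactone carbonyl and the peri 8-methoxy oxygen, so chloride attacks only that methyl group (chelation-controlled Lewis-acid demethylation of an ortho-carbonyl aryl methyl ether) and the 6-methoxy group, the ketone and C3 are left alone.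

**Compound list**
1 | 2,4-dimethoxy-6-methylbenzoic acid | Cc1cc(OC)cc(OC)c1C(=O)O | starting material
2 | 3-bromoprop-1-ene (allyl bromide) | C=CCBr | starting material
3 | lithium 2-(lithiomethyl)-4,6-dimethoxybenzoate (lateral dianion) | [Li]Cc1cc(OC)cc(OC)c1C(=O)O[Li] | intermediate (not isolated)
4 | lithium 2-(but-3-en-1-yl)-4,6-dimethoxybenzoate | C=CCCc1cc(OC)cc(OC)c1C(=O)O[Li] | intermediate (not isolated)
5 | 2-(but-3-en-1-yl)-4,6-dimethoxybenzoic acid | C=CCCc1cc(OC)cc(OC)c1C(=O)O | intermediate
6 | (3S)-3-ethenyl-6,8-dimethoxy-3,4-dihydro-1H-isochromen-1-one | C=C[C@@H]1Cc2cc(OC)cc(OC)c2C(=O)O1 | intermediate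
7 | 6-bromohex-1-ene | C=CCCCCBr | starting material
8 | pentanoyl chloride | CCCCC(=O)Cl | starting material
9 | hex-5-en-1-ylmagnesium bromide | C=CCCCC[Mg]Br | intermediate (not isolated)
10 | undec-10-en-5-one | CCCCC(=O)CCCCC=C | intermediate
11 | (3S)-6,8-dimethoxy-3-[(1E)-7-oxoundec-1-en-1-yl]-3,4-dihydro-1H-isochromen-1-one | CCCCC(=O)CCCC/C=C/[C@@H]1Cc2cc(OC)cc(OC)c2C(=O)O1 | intermediate (not isolated)
12 | (3R)-6,8-dimethoxy-3-(7-oxoundecyl)-3,4-dihydro-1H-isochromen-1-one | CCCCC(=O)CCCCCC[C@@H]1Cc2cc(OC)cc(OC)c2C(=O)O1 | intermediate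
13 | (3R)-8-[(dichloroboranyl)oxy]-6-methoxy-3-(7-oxoundecyl)-3,4-dihydro-1H-isochromen-1-one | CCCCC(=O)CCCCCC[C@@H]1Cc2cc(OC)cc(OB(Cl)Cl)c2C(=O)O1 | intermediate (not isolated)
14 | (3R)-8-hydroxy-6-methoxy-3-(7-oxoundecyl)-3,4-dihydro-1H-isochromen-1-one | CCCCC(=O)CCCCCC[C@@H]1Cc2cc(OC)cc(O)c2C(=O)O1 | target

**Step count and risks**
Total: 5 steps (isolated products 5, 6, 10, 12, 14). Longest linear sequence: 4 steps (1 → 5 → 6 → 12 → 14; steps 1, 2, 4, 5).

Most likely to fail, step 2 (the proposed new reaction). The π-allyl intermediate has benzylic β-hydrogens and may eliminate to the aryl diene, the enantioselectivity with a carboxylate nucleophile is untested, and the allylic lactone could re-ionise if zerovalent palladium builds up. The fallback uses only known chemistry, sets out from 8 and comes back at 12. Commercial 8-bromooct-1-ene and Mg give oct-7-en-1-ylmagnesium bromide F1, which is acylated with 8 (Fe(acac)3, THF, −78 °C) to tridec-12-en-5-one F2. Buffered mCPBA epoxidation (NaHCO3, CH2Cl2, 0 °C → rt) gives rac-11-(oxiran-2-yl)undecan-5-one F3. Jacobsen hydrolytic kinetic resolution (0.55 equiv H2O, the (salen)Co(OAc) enantiomer that hydrolyses the (S)-epoxide) leaves (R)-11-(oxiran-2-yl)undecan-5-one F4. Carboxylate-directed ortho C–H alkylation of commercial 2,4-dimethoxybenzoic acid with F4 (Pd(OAc)2 5 mol%, KOAc, (CF3)2CHOH, 75 °C) then gives 12 directly: the arylpalladium opens the epoxide at its terminal carbon, the C–O stereocenter is retained, and the hydroxy acid lactonises. Step 5 follows unchanged.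

Second, step 4. The vinyl group of 6 is a hindered, allylic-oxygenated olefin and may metathesise slowly, and the allylic lactone C–O bond of 11 could undergo hydrogenolysis or double-bond migration during hydrogenation. The fallback sets out from 6 and comes back at 12. Hydroboration of 6 with 9-BBN-H (THF, rt) gives (3R)-3-[2-(9-borabicyclo[3.3.1]nonan-9-yl)ethyl]-6,8-dimethoxy-3,4-dihydro-1H-isochromen-1-one F5, used without isolation. A B-alkyl Suzuki–Miyaura alkyl–alkyl coupling (Pd(OAc)2 4 mol%, PCy3 8 mol%, K3PO4·H2O, THF, rt) with 1-bromononan-5-one F6 then gives 12 with no alkene ever placed next to C3. F6 is made from commercial 5-bromopentanoyl chloride and n-BuMgCl with Fe(acac)3 in THF at −78 °C.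

Third, step 1. Ring lithiation between the two methoxy groups or over-alkylation of the dianion could lower the yield. The fallback sets out from 1 and comes back at 5, working with an ester monoanion instead of the acid dianion. Compound 1 is converted into methyl 2,4-dimethoxy-6-methylbenzoate F7 (MeI, K2CO3, DMF). Lateral lithiation (LiN(iPr)2, THF, −78 °C) and allylation with 2 give methyl 2-(but-3-en-1-yl)-4,6-dimethoxybenzoate F8. Hydrolysis of the hindered ester (NaOH, DMSO/H2O, 100 °C, then HCl) returns 5.

**Further compounds**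
F1 | step 2 | oct-7-en-1-ylmagnesium bromide | C=CCCCCCC[Mg]Br
F2 | step 2 | tridec-12-en-5-one | CCCCC(=O)CCCCCCC=C
F3 | step 2 | rac-11-(oxiran-2-yl)undecan-5-one | CCCCC(=O)CCCCCCC1CO1
F4 | step 2 | (R)-11-(oxiran-2-yl)undecan-5-one | CCCCC(=O)CCCCCC[C@@H]1CO1
F5 | step 4 | (3R)-3-[2-(9-borabicyclo[3.3.1]nonan-9-yl)ethyl]-6,8-dimethoxy-3,4-dihydro-1H-isochromen-1-one | C1CC2CCCC(C1)B2CC[C@@H]1Cc2cc(OC)cc(OC)c2C(=O)O1
F6 | step 4 | 1-bromononan-5-one | BrCCCCC(=O)CCCC
F7 | step 1 | methyl 2,4-dimethoxy-6-methylbenzoate | Cc1cc(OC)cc(OC)c1C(=O)OC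
F8 | step 1 | methyl 2-(but-3-en-1-yl)-4,6-dimethoxybenzoate | C=CCCc1cc(OC)cc(OC)c1C(=O)OC
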